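**Plan**
- Enabling feature: ring A has C5–OH para to C8–OMe, with C7–OMe and C6–H between them, and is fused to ring C through C4a=C8a. This is a mono-O-methyl hydroquinone annulated to an alkene, the pattern a 4-alkenyl-4-methoxycyclobutenone delivers.
- Cuts, in order: the benzyl masks on O3 and O2'; C4a–C5 (with C5–C8 rejoined to a four-membered ring); O–CH3 at C8; C8–C8a (carbonyl addition); C2–C1' (cross-coupling).
- Forward: ring C is bought as 3-hydroxy-4-pyranone and ring B is coupled to C2. The squarate-derived four-membered ring is then attached at the future C8a, and ring A closes last.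
- Stereochemistry: the target is achiral. The one isolable stereocentre on the way (the quaternary cyclobutenone carbon) is racemic and vanishes when ring A aromatizes.
- The C5 phenol is set free by the ring closure itself, so only two benzyl ethers are removed at the end.

Key step: step 9

Assumption: the three starting materials are taken as purchasable, all chiral intermediates are racemates, and "future Cn" refers to flavone numbering.

**Step 1**
Reactants: 1 3-hydroxy-4H-pyran-4-one (pyromeconic acid)
Product: 2 3-hydroxy-2-iodo-4H-pyran-4-one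
Conditions: NIS, DMF, 0 °C to rt, dark
Reagents that add atoms: N-iodosuccinimide, O=C1CCC(=O)N1I
Why: Electrophilic iodination of an enol: the 3-hydroxyl group activates only the adjacent C2, the same site at which kojic acid and related 3-hydroxy-4-pyranones are C-halogenated, so 2 should form as a single regioisomer.

**Step 2**
Reactants: 2 3-hydroxy-2-iodo-4H-pyran-4-one
Product: 3 3-(benzyloxy)-2-iodo-4H-pyran-4-one
Conditions: BnBr, K2CO3, DMF, rt
Reagents that add atoms: benzyl bromide, BrCc1ccccc1
Why: Williamson ether synthesis on the acidic enolic hydroxyl proceeds with a weak base at room temperature, fast enough to outrun displacement of the vinylogous acyl iodide.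

**Step 3**
Reactants: 4 2-bromo-5-methoxyphenol
Product: 5 2-(benzyloxy)-1-bromo-4-methoxybenzene
Conditions: BnBr, K2CO3, acetone, reflux
Reagents that add atoms: benzyl bromide, BrCc1ccccc1
Why: Williamson ether synthesis of a phenol, which installs the same hydrogenolysable mask on O2' as on O3.

**Step 4**
Reactants: 5 2-(benzyloxy)-1-bromo-4-methoxybenzene
Product: 6 2-[2-(benzyloxy)-4-methoxyphenyl]-4,4,5,5-tetramethyl-1,3,2-dioxaborolane
Conditions: B2pin2, PdCl2(dppf) (cat.), KOAc, 1,4-dioxane, 90 °C
Reagents that add atoms: bis(pinacolato)diboron, CC1(C)OB(OC1(C)C)B1OC(C)(C)C(C)(C)O1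
Why: Miyaura borylation turns the electron-rich aryl bromide into a pinacol boronate that resists protodeboronation better than the free ortho-alkoxy boronic acid, and the benzyl and methyl ethers are inert to it.

**Step 5**
Reactants: 3 3-(benzyloxy)-2-iodo-4H-pyran-4-one; 6 2-[2-(benzyloxy)-4-methoxyphenyl]-4,4,5,5-tetramethyl-1,3,2-dioxaborolane
Product: 7 3-(benzyloxy)-2-[2-(benzyloxy)-4-methoxyphenyl]-4H-pyran-4-one
Conditions: Pd(OAc)2 (cat.), SPhos (cat.), K3PO4, 1,4-dioxane/H2O, 80 °C
Reagents that add atoms: none
Why: Suzuki–Miyaura coupling forms C2–C1', since the C–I bond of the electron-poor pyranone adds readily to zerovalent palladium, SPhos copes with the two ortho benzyloxy groups, and the phosphate base is mild enough for the pyranone ring.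

**Step 6**
Reactants: 8 dimethyl squarate (3,4-dimethoxycyclobut-3-ene-1,2-dione)
Product: 10 3-methoxycyclobut-3-ene-1,2-dione, via 4-hydroxy-2,3-dimethoxycyclobut-2-en-1-one 9 (not isolated)
Conditions: LiAlH(OtBu)3, THF, −78 to 0 °C; aq. HCl, then cat. conc. HCl, CH2Cl2, rt; used fresh
Reagents that add atoms: water, O (one molecule enters as the new carbonyl oxygen, one leaves from the carbinol carbon)
Why: Bulky LiAlH(OtBu)3 adds one hydride 1,2 to one of the two equivalent carbonyl groups, and acid then ionizes racemic carbinol 9 to a methoxy-stabilized cyclobutenyl cation that takes up water at its far end and expels methanol, which is the standard transposition of squarate adducts to substituted cyclobutenediones.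

**Step 7**
Reactants: 7 3-(benzyloxy)-2-[2-(benzyloxy)-4-methoxyphenyl]-4H-pyran-4-one; 10 3-methoxycyclobut-3-ene-1,2-dione
Product: 12 4-{5-(benzyloxy)-6-[2-(benzyloxy)-4-methoxyphenyl]-4-oxo-4H-pyran-2-yl}-4-hydroxy-3-methoxycyclobut-2-en-1-one (racemic), via pyranonylmagnesium chloride 11 (not isolated)
Conditions: TMPMgCl·LiCl (1.1 equiv), THF, −40 °C; cannulated into 10 (1.3 equiv), THF, −78 °C; aq. NH4Cl at −78 °C
Reagents that add atoms: none
Why: Deprotonative metalation with a hindered TMP-metal amide removes the most acidic ring proton, C6–H beside the ring oxygen (the counterpart of C2–H of chromones, which such bases metalate), and Grignard reagent 11 then adds 1,2 to the carbonyl of 10 that adjoins the methoxy-bearing carbon because the other carbonyl is deactivated as a vinylogous ester, the new quaternary stereocentre arising as a racemate that needs no control.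

**Step 8**
Reactants: 12 4-{5-(benzyloxy)-6-[2-(benzyloxy)-4-methoxyphenyl]-4-oxo-4H-pyran-2-yl}-4-hydroxy-3-methoxycyclobut-2-en-1-one
Product: 13 4-{5-(benzyloxy)-6-[2-(benzyloxy)-4-methoxyphenyl]-4-oxo-4H-pyran-2-yl}-3,4-dimethoxycyclobut-2-en-1-one (racemic)
Conditions: MeI (excess), Ag2O, 4 Å MS, MeCN, rt, dark
Reagents that add atoms: iodomethane, CI
Why: Purdie methylation (Ag2O/MeI), the usual way to etherify tertiary 4-hydroxycyclobutenones, works without a free alkoxide and so avoids base-induced cleavage of the strained ring, while iodomethane is too soft to O-methylate the pyranone carbonyl to a pyrylium salt as methyl triflate might; the stereocentre is not touched.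

**Step 9**
Reactants: 13 4-{5-(benzyloxy)-6-[2-(benzyloxy)-4-methoxyphenyl]-4-oxo-4H-pyran-2-yl}-3,4-dimethoxycyclobut-2-en-1-one
Product: 16 3-(benzyloxy)-2-[2-(benzyloxy)-4-methoxyphenyl]-5-hydroxy-7,8-dimethoxy-4H-chromen-4-one, via (Z)-dienylketene 14 (not isolated), via 4aH-chromene-4,5-dione 15 (not isolated)
Conditions: p-xylene (0.01 M, degassed), 138 °C, Ar
Reagents that add atoms: none
Why: Proposed new method: heat breaks the bond between the carbonyl carbon and the quaternary carbon of 13 in a conrotatory four-electron electrocyclic opening, and in the resulting ketene 14 the ketene carbon (future C5) and the pyranone CH carbon (future C4a) are the termini of a hexatriene-type array that closes to 15 and tautomerizes to phenol 16. The closest known reaction type is the Moore rearrangement of 4-alkenyl-, 4-aryl- and 4-heteroaryl-4-alkoxycyclobutenones to mono-O-alkyl hydroquinones, and what is new is a 4-pyranone C=C bond as the third pi component. Ring A, the only ring formed, closes by a thermal disrotatory six-electron electrocyclization at C4a–C5, which is polarity-matched (future C4a is the nucleophilic beta carbon of the ring enol ether, the ketene carbon is the electrophile) and costs less resonance energy than the known closures onto benzene rings. The torquoselectivity required is outward rotation of the methoxy group on the quaternary carbon, the general preference of donor substituents in cyclobutenone opening, which swings the pyranonyl group inward beside the ketene (Z geometry of 14). Site selectivity is built in, because the attached pyranone carbon (future C8a) has the ring oxygen as its other neighbour, so the quaternary carbon can only become C8, the methoxy-bearing alkene carbon C7, the alkene CH C6 and the carbonyl carbon C5, without any 5,6,7 isomer. No lasting stereocentre is created: C4a–H of 15 lies between two carbonyl groups, so enolization to the C4=O-chelated phenol is fast and irreversible, erases the racemic centre and pulls the reversible opening forward, while high dilution under argon keeps the ketene from other partners.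

**Step 10**
Reactants: 16 3-(benzyloxy)-2-[2-(benzyloxy)-4-methoxyphenyl]-5-hydroxy-7,8-dimethoxy-4H-chromen-4-one
Product: 17 3,5-dihydroxy-2-(2-hydroxy-4-methoxyphenyl)-7,8-dimethoxy-4H-chromen-4-one (3,5,2'-trihydroxy-7,8,4'-trimethoxyflavone)
Conditions: H2 (1 atm), Pd/C, EtOAc/MeOH, rt
Reagents that add atoms: none
Why: Catalytic hydrogenolysis cleaves both benzylic C–O bonds under neutral conditions that leave the three methyl ethers, the chelated C5 phenol and the tetrasubstituted C2=C3 bond alone and give acid-induced Wessely–Moser isomerization of ring A no chance.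

**Compound list**
1 | 3-hydroxy-4H-pyran-4-one | O=c1ccocc1O | starting material
2 | 3-hydroxy-2-iodo-4H-pyran-4-one | O=c1ccoc(I)c1O | intermediate
3 | 3-(benzyloxy)-2-iodo-4H-pyran-4-one | O=c1ccoc(I)c1OCc1ccccc1 | intermediate
4 | 2-bromo-5-methoxyphenol | COc1ccc(Br)c(O)c1 | starting material
5 | 2-(benzyloxy)-1-bromo-4-methoxybenzene | COc1ccc(Br)c(OCc2ccccc2)c1 | intermediate
6 | 2-[2-(benzyloxy)-4-methoxyphenyl]-4,4,5,5-tetramethyl-1,3,2-dioxaborolane | COc1ccc(B2OC(C)(C)C(C)(C)O2)c(OCc2ccccc2)c1 | intermediate
7 | 3-(benzyloxy)-2-[2-(benzyloxy)-4-methoxyphenyl]-4H-pyran-4-one | COc1ccc(-c2occc(=O)c2OCc2ccccc2)c(OCc2ccccc2)c1 | intermediate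
8 | dimethyl squarate | COC1=C(OC)C(=O)C1=O | starting material
9 | 4-hydroxy-2,3-dimethoxycyclobut-2-en-1-one (racemic, not isolated) | COC1=C(OC)C(O)C1=O | intermediate
10 | 3-methoxycyclobut-3-ene-1,2-dione | COC1=CC(=O)C1=O | intermediate
11 | {5-(benzyloxy)-6-[2-(benzyloxy)-4-methoxyphenyl]-4-oxo-4H-pyran-2-yl}magnesium chloride (LiCl complex, not isolated) | COc1ccc(-c2oc([Mg]Cl)cc(=O)c2OCc2ccccc2)c(OCc2ccccc2)c1 | intermediate
12 | 4-{5-(benzyloxy)-6-[2-(benzyloxy)-4-methoxyphenyl]-4-oxo-4H-pyran-2-yl}-4-hydroxy-3-methoxycyclobut-2-en-1-one (racemic) | COc1ccc(-c2oc(C3(O)C(OC)=CC3=O)cc(=O)c2OCc2ccccc2)c(OCc2ccccc2)c1 | intermediate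
13 | 4-{5-(benzyloxy)-6-[2-(benzyloxy)-4-methoxyphenyl]-4-oxo-4H-pyran-2-yl}-3,4-dimethoxycyclobut-2-en-1-one (racemic) | COc1ccc(-c2oc(C3(OC)C(OC)=CC3=O)cc(=O)c2OCc2ccccc2)c(OCc2ccccc2)c1 | intermediate
14 | (3Z)-4-{5-(benzyloxy)-6-[2-(benzyloxy)-4-methoxyphenyl]-4-oxo-4H-pyran-2-yl}-3,4-dimethoxybuta-1,3-dien-1-one (not isolated) | O=C=C/C(OC)=C(/OC)c1cc(=O)c(OCc2ccccc2)c(-c2ccc(OC)cc2OCc2ccccc2)o1 | intermediate
15 | 3-(benzyloxy)-2-[2-(benzyloxy)-4-methoxyphenyl]-7,8-dimethoxy-4aH-chromene-4,5-dione (racemic, not isolated) | COC1=CC(=O)C2C(=O)C(OCc3ccccc3)=C(c3ccc(OC)cc3OCc3ccccc3)OC2=C1OC | intermediate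
16 | 3-(benzyloxy)-2-[2-(benzyloxy)-4-methoxyphenyl]-5-hydroxy-7,8-dimethoxy-4H-chromen-4-one | COc1ccc(-c2oc3c(OC)c(OC)cc(O)c3c(=O)c2OCc2ccccc2)c(OCc2ccccc2)c1 | intermediate
17 | 3,5,2'-trihydroxy-7,8,4'-trimethoxyflavone | COc1ccc(-c2oc3c(OC)c(OC)cc(O)c3c(=O)c2O)c(O)c1 | target

**Total step count:** 10.
**Longest linear sequence:** 7 steps (1, 2, 5, 7, 8, 9, 10). The branch 3, 4, 5, 7, 8, 9, 10 is equally long.

**Steps most likely to fail**

**Step 9.**
- What may go wrong: the ring-opened ketene may not engage the cross-conjugated, electron-poor pyranone double bond fast enough. Reclosure, ketene oligomerization or capture by traces of nucleophile would then consume the material.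
- Fallback (known chemistry, ring A bought and ring C closed onto it): it sets out from 5.
- Bromine–lithium exchange (n-BuLi, THF, −78 °C) gives [2-(benzyloxy)-4-methoxyphenyl]lithium F1, which DMF formylates to 2-(benzyloxy)-4-methoxybenzaldehyde F2.
- Claisen–Schmidt condensation of F2 with purchased 1-(2-hydroxy-3,4,6-trimethoxyphenyl)ethanone (CC(=O)c1c(O)c(OC)c(OC)cc1OC; KOH, EtOH) should give (E)-3-[2-(benzyloxy)-4-methoxyphenyl]-1-(2-hydroxy-3,4,6-trimethoxyphenyl)prop-2-en-1-one F3. Only one phenol is free in F3, so the 5,7,8 pattern cannot be scrambled.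
- Catalytic I2 in DMSO at 130 °C closes and dehydrogenates F3 to 2-[2-(benzyloxy)-4-methoxyphenyl]-5,7,8-trimethoxy-4H-chromen-4-one F4.
- Dimethyldioxirane epoxidizes C2=C3 to racemic 2-[2-(benzyloxy)-4-methoxyphenyl]-2,3-epoxy-5,7,8-trimethoxychroman-4-one F5. Catalytic TsOH opens it to 2-[2-(benzyloxy)-4-methoxyphenyl]-3-hydroxy-5,7,8-trimethoxy-4H-chromen-4-one F6.
- BCl3 in CH2Cl2 (−78 to 0 °C) then removes the carbonyl-chelated 5-O-methyl group and the benzyl ether, and the route is rejoined at 17.

**Step 7.**
- What may go wrong: metalation may occur beside the carbonyl group instead of beside the ring oxygen, with ring opening to follow. The metalated pyranone may self-condense. The vinylic C–H of the dione may transfer a proton, or attack may occur at its vinylogous ester carbon.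
- Fallback (halogen–metal exchange in place of direct deprotonation): it sets out from 7.
- The magnesium-free base TMPZnCl·LiCl (THF, rt), which metalates chromones beside the ring oxygen, should give {5-(benzyloxy)-6-[2-(benzyloxy)-4-methoxyphenyl]-4-oxo-4H-pyran-2-yl}zinc chloride F7.
- Iodolysis with I2 gives 3-(benzyloxy)-2-[2-(benzyloxy)-4-methoxyphenyl]-6-iodo-4H-pyran-4-one F8, whose regiochemistry can be checked on an isolated compound.
- Iodine–magnesium exchange with iPrMgCl·LiCl (THF, −78 °C) then produces the Grignard reagent free of amine and excess base. The route is rejoined at 11, which is added to 10 as before to give 12.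

**Step 8.**
- What may go wrong: alkylation of the hindered, electron-poor tertiary carbinol may be sluggish, with cleavage or rearrangement of the strained ring competing over long reaction times.
- Fallback (methylation moved behind the ring closure): it sets out from 12.
- Heating 12 in degassed p-xylene (138 °C, Ar) should take it through the 4-hydroxy dienylketene F9 and the 8-hydroxy-4aH-chromene-4,5-dione F10. The product is 3-(benzyloxy)-2-[2-(benzyloxy)-4-methoxyphenyl]-5,8-dihydroxy-7-methoxy-4H-chromen-4-one F11, which is handled with exclusion of air.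
- One equivalent of Me2SO4 with K2CO3 in acetone methylates only the free C8 phenol, because the C5 phenol is held in the hydrogen bond to C4=O. This is the classical partial methylation of 5,8-dihydroxyflavones, and the route is rejoined at 16.

**Further compounds**
F1 | step 9 | [2-(benzyloxy)-4-methoxyphenyl]lithium | [Li]c1ccc(OC)cc1OCc1ccccc1
F2 | step 9 | 2-(benzyloxy)-4-methoxybenzaldehyde | COc1ccc(C=O)c(OCc2ccccc2)c1
F3 | step 9 | (E)-3-[2-(benzyloxy)-4-methoxyphenyl]-1-(2-hydroxy-3,4,6-trimethoxyphenyl)prop-2-en-1-one | COc1ccc(/C=C/C(=O)c2c(O)c(OC)c(OC)cc2OC)c(OCc2ccccc2)c1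
F4 | step 9 | 2-[2-(benzyloxy)-4-methoxyphenyl]-5,7,8-trimethoxy-4H-chromen-4-one | COc1ccc(-c2cc(=O)c3c(OC)cc(OC)c(OC)c3o2)c(OCc2ccccc2)c1
F5 | step 9 | 2-[2-(benzyloxy)-4-methoxyphenyl]-2,3-epoxy-5,7,8-trimethoxychroman-4-one (racemic, cis-fused) | COc1ccc(C23OC2C(=O)c2c(OC)cc(OC)c(OC)c2O3)c(OCc2ccccc2)c1
F6 | step 9 | 2-[2-(benzyloxy)-4-methoxyphenyl]-3-hydroxy-5,7,8-trimethoxy-4H-chromen-4-one | COc1ccc(-c2oc3c(OC)c(OC)cc(OC)c3c(=O)c2O)c(OCc2ccccc2)c1
F7 | step 7 | {5-(benzyloxy)-6-[2-(benzyloxy)-4-methoxyphenyl]-4-oxo-4H-pyran-2-yl}zinc chloride | COc1ccc(-c2oc([Zn]Cl)cc(=O)c2OCc2ccccc2)c(OCc2ccccc2)c1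
F8 | step 7 | 3-(benzyloxy)-2-[2-(benzyloxy)-4-methoxyphenyl]-6-iodo-4H-pyran-4-one | COc1ccc(-c2oc(I)cc(=O)c2OCc2ccccc2)c(OCc2ccccc2)c1
F9 | step 8 | (3Z)-4-{5-(benzyloxy)-6-[2-(benzyloxy)-4-methoxyphenyl]-4-oxo-4H-pyran-2-yl}-4-hydroxy-3-methoxybuta-1,3-dien-1-one | O=C=C/C(OC)=C(/O)c1cc(=O)c(OCc2ccccc2)c(-c2ccc(OC)cc2OCc2ccccc2)o1
F10 | step 8 | 3-(benzyloxy)-2-[2-(benzyloxy)-4-methoxyphenyl]-8-hydroxy-7-methoxy-4aH-chromene-4,5-dione (racemic) | COC1=CC(=O)C2C(=O)C(OCc3ccccc3)=C(c3ccc(OC)cc3OCc3ccccc3)OC2=C1O
F11 | step 8 | 3-(benzyloxy)-2-[2-(benzyloxy)-4-methoxyphenyl]-5,8-dihydroxy-7-methoxy-4H-chromen-4-one | COc1ccc(-c2oc3c(O)c(OC)cc(O)c3c(=O)c2OCc2ccccc2)c(OCc2ccccc2)c1
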